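**Plan**

1. Retrosynthesis: the two aryl MOM ethers come off first and C2 is traced back to the lactol level (C2–H ⇐ C2–SePh ⇐ C2–OH). The dihydropyran ring is then cut at O1–C2 and C3–C4 in one operation, giving an A-ring o-quinone methide and a B-ring arylacetaldehyde.
2. Enabling feature: in ring A the phenolic O1 on C8a stands next to the benzylic C4 on C4a, so O1–C8a–C4a–C4 is a latent 1-oxadiene (o-quinone methide). The C5 methoxy group blocks the other flank and the C7–OH is para, so only O1 can close the pyran ring.
3. The C8 formyl group lies between two ring oxygens, so the A-ring precursor is the C2v-symmetric 2,6-dihydroxy-4-methoxybenzaldehyde with two identical free positions. The aldehyde is bought rather than introduced late; because it rules out hydride steps after fragment union, C2 enters at the aldehyde level and loses its oxygen by a neutral selenide/tin hydride sequence.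
4. Forward: sulfonylmethylation of ring A (1 step); MOM protection, ester reduction, ortho-lithiation/prenylation and oxidation for ring B (4 steps). Both benzene rings are bought; the pyran ring is the only ring formed, by an amine-catalysed [4+2] annulation that also joins the two halves.
5. Stereochemistry: the only stereocentre, C3 (R), is set in the annulation by the (R)-diarylprolinol silyl ether through facial control of the enamine and is not touched afterwards; C2 is a transient epimer mixture.
6. End game: Mitsunobu-type selenenylation of the lactol, radical deselenation, acidic MOM cleavage.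

Key step: step 6

Remark: chroman numbering is used throughout (O1, C2, C3, C4, C4a, C5–C8, C8a; ring B primed). C2 of compounds 11–13 is an epimer mixture that becomes CH2 in step 8. Paraformaldehyde, MOMCl and prenyl bromide are treated as reagents.

**Route**

Step 1
Reactants: 1 2,6-dihydroxy-4-methoxybenzaldehyde
Product: 2 2,6-dihydroxy-4-methoxy-3-[(4-methylbenzenesulfonyl)methyl]benzaldehyde
Conditions: (CH2O)n (1.0 equiv), TolSO2Na (1.5 equiv), HCO2H/H2O, rt; 1 in slight excess
Reagents that add atoms: paraformaldehyde, as formaldehyde (C=O); sodium p-toluenesulfinate (Cc1ccc(cc1)S(=O)[O-].[Na+])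
Why: Mannich-type three-component sulfonylmethylation (hydroxymethylation of the electron-rich ring, acid-promoted ionisation, capture by sulfinate) should give the mono-adduct, and because 1 is C2v-symmetric its two free ring positions (each between an OH and the OMe) are identical, so only one regioisomer can form.

Step 2
Reactants: 3 methyl 2-(2,4-dihydroxyphenyl)acetate
Product: 4 methyl 2-[2,4-bis(methoxymethoxy)phenyl]acetate
Conditions: MOMCl (3 equiv), iPr2NEt (4 equiv), CH2Cl2, 0 °C → rt
Reagents that add atoms: chloromethyl methyl ether (COCCl)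
Why: Standard O-alkylation of both phenols (MOM ether formation), which masks the B-ring phenols until the last step and provides the two directing groups for the later ortho-lithiation.

Step 3
Reactants: 4 methyl 2-[2,4-bis(methoxymethoxy)phenyl]acetate
Product: 5 2-[2,4-bis(methoxymethoxy)phenyl]ethanol
Conditions: LiAlH4, THF, 0 °C
Reagents that add atoms: none
Why: Hydride reduction of the ester to the primary alcohol leaves the MOM acetals intact and removes the enolisable ester before the organolithium step.

Step 4
Reactants: 5 2-[2,4-bis(methoxymethoxy)phenyl]ethanol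
Product: 7 2-[2,4-bis(methoxymethoxy)-3-(3-methylbut-2-en-1-yl)phenyl]ethanol, via dilithio alkoxide 6 (not isolated)
Conditions: n-BuLi (2.3 equiv), THF, 0 °C → rt; then CuBr·SMe2 (10 mol%), prenyl bromide (1.1 equiv), −78 → 0 °C; aq. work-up
Reagents that add atoms: prenyl bromide (CC(C)=CCBr)
Why: Directed ortho-metalation in which, after O-deprotonation, the second equivalent of n-BuLi lithiates the ring carbon flanked by both OMOM groups (the cooperatively activated site), and copper-catalysed SN2 capture by prenyl bromide should give the linear prenyl arene while the aggregated lithium alkoxide stays unreactive at low temperature.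

Step 5
Reactants: 7 2-[2,4-bis(methoxymethoxy)-3-(3-methylbut-2-en-1-yl)phenyl]ethanol
Product: 8 2-[2,4-bis(methoxymethoxy)-3-(3-methylbut-2-en-1-yl)phenyl]acetaldehyde
Conditions: Dess–Martin periodinane (1.2 equiv), CH2Cl2, 0 °C → rt; used at once
Reagents that add atoms: none
Why: Dess–Martin oxidation converts the primary alcohol to the arylacetaldehyde under near-neutral conditions that spare the MOM acetals and the trisubstituted alkene, and the enolisable aldehyde is carried on without storage.

Step 6
Reactants: 2 2,6-dihydroxy-4-methoxy-3-[(4-methylbenzenesulfonyl)methyl]benzaldehyde; 8 2-[2,4-bis(methoxymethoxy)-3-(3-methylbut-2-en-1-yl)phenyl]acetaldehyde (1.5 equiv)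
Product: 12 (3R)-3-[2,4-bis(methoxymethoxy)-3-(3-methylbut-2-en-1-yl)phenyl]-2,7-dihydroxy-5-methoxy-3,4-dihydro-2H-chromene-8-carbaldehyde (C2 epimers), via o-quinone methide 9 (not isolated), via enamine 10 (not isolated), via aminal cycloadduct 11 (not isolated)
Conditions: (R)-α,α-diphenylprolinol trimethylsilyl ether (20 mol%), NaHCO3 (2.5 equiv), CHCl3, 0 °C → rt; aqueous work-up
Reagents that add atoms: water (O), which returns the C2 hydroxyl oxygen when aminal 11 is hydrolysed
Why: Hydrogencarbonate deprotonates the C8a–OH of 2 and 1,4-elimination of sulfinate gives the o-quinone methide 9 (1-oxadiene O1=C8a–C4a=C4, made more electrophilic by the C8 formyl group), while the amine condenses with 8 to the (E)-enamine 10. The enamine carbon that becomes C3 adds to the exocyclic methylene C4 and the phenoxide O1 then closes onto the iminium carbon C2 in a 6-exo-trig mode (a stepwise, formally inverse-electron-demand oxa-[4+2] annulation) to give aminal 11, whose hydrolysis on work-up returns the catalyst and lets the ring settle as the six-membered lactol 12. The closest known reaction type is the diarylprolinol silyl ether-catalysed [4+2] annulation of enolisable aldehydes with o-quinone methides released in situ from 2-(sulfonylmethyl)phenols. C3 is set in the C–C bond-forming event by the catalyst: the CPh2OTMS group shields one face of the s-trans (E)-enamine, the electrophile enters from the open face, and because the CIP order at C3 is C2 > aryl > C4 the (R)-catalyst should deliver (3R), while the hemiacetal centre C2 is not controlled and is erased in step 8. Regio- and chemoselectivity are secured by ring A itself: only O1 is ortho to the methylene, the C5 methoxy group blocks the other flank, the C7–OH is para and hydrogen-bonded to the formyl group, and this hindered, deactivated aryl aldehyde should compete neither with 8 for the bulky amine nor with 9 for the enamine. The step also needs the product to keep its ee, which is expected because 12 rests mainly as the closed lactol and an α,α-disubstituted aldehyde re-forms an enamine with the bulky catalyst only slowly.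

Step 7
Reactants: 12 (3R)-3-[2,4-bis(methoxymethoxy)-3-(3-methylbut-2-en-1-yl)phenyl]-2,7-dihydroxy-5-methoxy-3,4-dihydro-2H-chromene-8-carbaldehyde (C2 epimers)
Product: 13 (3R)-3-[2,4-bis(methoxymethoxy)-3-(3-methylbut-2-en-1-yl)phenyl]-7-hydroxy-5-methoxy-2-(phenylselanyl)-3,4-dihydro-2H-chromene-8-carbaldehyde (C2 epimers)
Conditions: n-Bu3P and N-(phenylseleno)phthalimide premixed, CH2Cl2, −20 °C → rt
Reagents that add atoms: N-(phenylseleno)phthalimide (O=C1c2ccccc2C(=O)N1[Se]c1ccccc1)
Why: Mitsunobu-type redox condensation (Grieco–Nicolaou selenenylation) in which the preformed selenophosphonium salt activates the hemiacetal hydroxyl, the only aliphatic OH in 12, and the soft, weakly basic selenolate replaces it under neutral conditions that should leave the hydrogen-bonded aryl aldehyde, the phenol, the MOM acetals, the prenyl alkene and C3 untouched, both C2 epimers being equally useful.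

Step 8
Reactants: 13 (3R)-3-[2,4-bis(methoxymethoxy)-3-(3-methylbut-2-en-1-yl)phenyl]-7-hydroxy-5-methoxy-2-(phenylselanyl)-3,4-dihydro-2H-chromene-8-carbaldehyde (C2 epimers)
Product: 14 (3R)-3-[2,4-bis(methoxymethoxy)-3-(3-methylbut-2-en-1-yl)phenyl]-7-hydroxy-5-methoxy-3,4-dihydro-2H-chromene-8-carbaldehyde
Conditions: n-Bu3SnH (1.5 equiv), AIBN (cat.), degassed toluene, 80 °C
Reagents that add atoms: none
Why: Radical chain reduction in which the stannyl radical abstracts the phenylselanyl group and the resulting α-aryloxyalkyl radical at C2 takes a hydrogen atom from Bu3SnH, so the helper oxidation level at C2 is removed without hydride or acid and the aldehyde, the alkene and the neighbouring C3 stereocentre should be unaffected.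

Step 9
Reactants: 14 (3R)-3-[2,4-bis(methoxymethoxy)-3-(3-methylbut-2-en-1-yl)phenyl]-7-hydroxy-5-methoxy-3,4-dihydro-2H-chromene-8-carbaldehyde
Product: 15 (3R)-3-[2,4-dihydroxy-3-(3-methylbut-2-en-1-yl)phenyl]-7-hydroxy-5-methoxy-3,4-dihydro-2H-chromene-8-carbaldehyde
Conditions: 3 M aq. HCl (cat.), MeOH, rt → 40 °C, short reaction time
Reagents that add atoms: none
Why: Acid-catalysed transacetalisation to methanol (MOM ether cleavage) should free the 2'- and 4'-phenols, with low acid strength, moderate temperature and short exposure chosen so that the prenyl group does not cyclise onto a neighbouring phenol, and C3 is not epimerisable.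

**Compound list**

1 | 2,6-dihydroxy-4-methoxybenzaldehyde | COc1cc(O)c(C=O)c(O)c1 | starting material
2 | 2,6-dihydroxy-4-methoxy-3-[(4-methylbenzenesulfonyl)methyl]benzaldehyde | COc1cc(O)c(C=O)c(O)c1CS(=O)(=O)c1ccc(C)cc1 | intermediate
3 | methyl 2-(2,4-dihydroxyphenyl)acetate | COC(=O)Cc1ccc(O)cc1O | starting material
4 | methyl 2-[2,4-bis(methoxymethoxy)phenyl]acetate | COCOc1ccc(CC(=O)OC)c(OCOC)c1 | intermediate
5 | 2-[2,4-bis(methoxymethoxy)phenyl]ethanol | COCOc1ccc(CCO)c(OCOC)c1 | intermediate
6 | lithium 2-[3-lithio-2,4-bis(methoxymethoxy)phenyl]ethoxide | [Li]OCCc1ccc(OCOC)c([Li])c1OCOC | intermediate (not isolated)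
7 | 2-[2,4-bis(methoxymethoxy)-3-(3-methylbut-2-en-1-yl)phenyl]ethanol | OCCc1ccc(OCOC)c(CC=C(C)C)c1OCOC | intermediate
8 | 2-[2,4-bis(methoxymethoxy)-3-(3-methylbut-2-en-1-yl)phenyl]acetaldehyde | O=CCc1ccc(OCOC)c(CC=C(C)C)c1OCOC | intermediate
9 | 2-hydroxy-4-methoxy-5-methylidene-6-oxocyclohexa-1,3-diene-1-carbaldehyde (o-quinone methide of ring A) | C=C1C(OC)=CC(O)=C(C=O)C1=O | intermediate (not isolated)
10 | (2R)-1-{(E)-2-[2,4-bis(methoxymethoxy)-3-(3-methylbut-2-en-1-yl)phenyl]ethenyl}-2-[diphenyl(trimethylsilyloxy)methyl]pyrrolidine | C[Si](C)(C)OC(c1ccccc1)(c1ccccc1)[C@H]1CCCN1/C=C/c1ccc(OCOC)c(CC=C(C)C)c1OCOC | intermediate (not isolated)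
11 | (3R)-3-[2,4-bis(methoxymethoxy)-3-(3-methylbut-2-en-1-yl)phenyl]-2-{(2R)-2-[diphenyl(trimethylsilyloxy)methyl]pyrrolidin-1-yl}-7-hydroxy-5-methoxy-3,4-dihydro-2H-chromene-8-carbaldehyde (C2 not defined) | COc1cc(O)c(C=O)c2c1C[C@H](c1ccc(OCOC)c(CC=C(C)C)c1OCOC)C(O2)N1CCC[C@@H]1C(c1ccccc1)(c1ccccc1)O[Si](C)(C)C | intermediate (not isolated)
12 | (3R)-3-[2,4-bis(methoxymethoxy)-3-(3-methylbut-2-en-1-yl)phenyl]-2,7-dihydroxy-5-methoxy-3,4-dihydro-2H-chromene-8-carbaldehyde (C2 epimers) | COc1cc(O)c(C=O)c2c1C[C@H](c1ccc(OCOC)c(CC=C(C)C)c1OCOC)C(O)O2 | intermediate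
13 | (3R)-3-[2,4-bis(methoxymethoxy)-3-(3-methylbut-2-en-1-yl)phenyl]-7-hydroxy-5-methoxy-2-(phenylselanyl)-3,4-dihydro-2H-chromene-8-carbaldehyde (C2 epimers) | COc1cc(O)c(C=O)c2c1C[C@H](c1ccc(OCOC)c(CC=C(C)C)c1OCOC)C([Se]c1ccccc1)O2 | intermediate
14 | (3R)-3-[2,4-bis(methoxymethoxy)-3-(3-methylbut-2-en-1-yl)phenyl]-7-hydroxy-5-methoxy-3,4-dihydro-2H-chromene-8-carbaldehyde | COc1cc(O)c(C=O)c2c1C[C@H](c1ccc(OCOC)c(CC=C(C)C)c1OCOC)CO2 | intermediate
15 | (3R)-3-[2,4-dihydroxy-3-(3-methylbut-2-en-1-yl)phenyl]-7-hydroxy-5-methoxy-3,4-dihydro-2H-chromene-8-carbaldehyde | COc1cc(O)c(C=O)c2c1C[C@H](c1ccc(O)c(CC=C(C)C)c1O)CO2 | target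

**Step count and risks**

Total step count: 9. Longest linear sequence: 8 steps (3 → 15, steps 2–9).

Steps most likely to fail:

1. Step 6 (organocatalytic annulation). The free secondary amine may be tied up by aza-Michael addition to 9 or by condensation with the A-ring aldehyde, so that turnover stalls and 9 oligomerises. Alternatively the product may lose enantiopurity through its ring-opened aldehyde form under the basic, amine-containing conditions. The fallback uses auxiliary control instead of catalysis, without free N–H amine or water. It sets out from 8, which is condensed with (2R,5R)-2,5-dimethylpyrrolidine over 4 Å molecular sieves in CH2Cl2 to give the isolated enamine (2R,5R)-1-{(E)-2-[2,4-bis(methoxymethoxy)-3-(3-methylbut-2-en-1-yl)phenyl]ethenyl}-2,5-dimethylpyrrolidine F1. Sulfone 2 is then treated with anhydrous Na2CO3 in toluene at 0 °C in the presence of F1; the released 9 should undergo the classical enamine/o-quinone methide cycloaddition anti to the methyl group that flanks the enamine carbon. This should give the isolable 2-aminochroman (3R)-3-[2,4-bis(methoxymethoxy)-3-(3-methylbut-2-en-1-yl)phenyl]-2-[(2R,5R)-2,5-dimethylpyrrolidin-1-yl]-7-hydroxy-5-methoxy-3,4-dihydro-2H-chromene-8-carbaldehyde F2, in which the 2,5-disubstituted pyrrolidine disfavours re-enamination by allylic strain. Brief hydrolysis of F2 with cold dilute aqueous HCl in THF, which protonates the liberated auxiliary at once, returns lactol 12, where the route is rejoined.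

2. Step 7 (lactol to selenide). Activation of the hemiacetal hydroxyl may be followed by loss of the C3 proton, giving the 3-aryl-4H-chromene and destroying the stereocentre, or the lactol may react through its open-chain form. The fallback avoids anomeric activation and sets out from 12. NaBH(OAc)3 in 1,2-dichloroethane should reduce only the aliphatic aldehyde of the open-chain tautomer, because the doubly ortho-oxygenated, hydrogen-bonded aryl aldehyde behaves as a vinylogous ester. This gives the diol 3-{(2R)-2-[2,4-bis(methoxymethoxy)-3-(3-methylbut-2-en-1-yl)phenyl]-3-hydroxypropyl}-2,6-dihydroxy-4-methoxybenzaldehyde F3. An intramolecular Mitsunobu etherification (PPh3, DIAD, THF, 0 °C, high dilution) then closes the ring without touching C3; the acidic C8a–OH is the only phenol that can reach the primary carbinol through a six-membered transition state. This gives 14 directly, so the route is rejoined at 14 and steps 7 and 8 are bypassed.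

3. Step 4 (ortho-lithiation/prenylation). The second lithiation may be incomplete, the alkoxide may be O-allylated, or SN2' capture may give the reverse-prenyl (1,1-dimethylallyl) isomer. The fallback uses cross-coupling instead of allylation of the organolithium and sets out from 5. The same dilithio species 6 is quenched with iodine to give 2-[3-iodo-2,4-bis(methoxymethoxy)phenyl]ethanol F4. A Stille coupling with tributyl(3-methylbut-2-en-1-yl)stannane (Pd(PPh3)4, CuI, CsF, DMF, 45 °C), which tolerates the free hydroxyl group, should then deliver 7, where the route is rejoined.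

Further compounds
F1 | step 6 | (2R,5R)-1-{(E)-2-[2,4-bis(methoxymethoxy)-3-(3-methylbut-2-en-1-yl)phenyl]ethenyl}-2,5-dimethylpyrrolidine | C[C@@H]1CC[C@@H](C)N1/C=C/c1ccc(OCOC)c(CC=C(C)C)c1OCOC
F2 | step 6 | (3R)-3-[2,4-bis(methoxymethoxy)-3-(3-methylbut-2-en-1-yl)phenyl]-2-[(2R,5R)-2,5-dimethylpyrrolidin-1-yl]-7-hydroxy-5-methoxy-3,4-dihydro-2H-chromene-8-carbaldehyde (C2 not defined) | COc1cc(O)c(C=O)c2c1C[C@H](c1ccc(OCOC)c(CC=C(C)C)c1OCOC)C(O2)N1[C@H](C)CC[C@H]1C
F3 | step 7 | 3-{(2R)-2-[2,4-bis(methoxymethoxy)-3-(3-methylbut-2-en-1-yl)phenyl]-3-hydroxypropyl}-2,6-dihydroxy-4-methoxybenzaldehyde | COc1cc(O)c(C=O)c(O)c1C[C@H](c1ccc(OCOC)c(CC=C(C)C)c1OCOC)CO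
F4 | step 4 | 2-[3-iodo-2,4-bis(methoxymethoxy)phenyl]ethanol | OCCc1ccc(OCOC)c(I)c1OCOC
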